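**Strategy**

The route rests on building ring A (the 3,4-dihydroxy-2-methoxy-6-methylbenzoyl ring), not buying it. In that ring the C2 and C4 oxygens are meta to each other, flank the C3 oxygen and sit ortho and para to the C1 carboxyl, with CH3 on C6: the imprint of a ketoester–enoate annulation. One base-mediated operation joins tert-butyl 4-(benzyloxy)acetoacetate and methyl crotonate through C1–C6 (conjugate addition) and C3–C4 (Dieckmann closure), giving the six-membered carbocycle with every substituent in place and the three oxygens already differentiated. Aromatization, O-benzylation, O-methylation and ester cleavage give the ring A acid; ring B is attached as orsellinaldehyde and oxidized, ring C as benzyl orsellinate, and one hydrogenolysis finishes.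

Key step: step 3

Remark: compounds 7–10 carry sp3 centres in the future ring A and are handled as racemic or diastereomeric mixtures, since these centres vanish at the arene stage and the target is achiral. Orsellinaldehyde is taken as purchasable.

**Route**

Step 1
Reactants: 1 benzyloxyacetyl chloride; 2 Meldrum's acid (2,2-dimethyl-1,3-dioxane-4,6-dione)
Product: 3 5-[2-(benzyloxy)-1-hydroxyethylidene]-2,2-dimethyl-1,3-dioxane-4,6-dione
Conditions: pyridine (2 equiv), CH2Cl2, 0 °C → rt
Reagents that add atoms: none
Why: C-acylation of the highly acidic Meldrum's acid by an acid chloride under pyridine is the standard entry to acyl Meldrum's acids and should give the enolized acyl derivative cleanly.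

Step 2
Reactants: 3 5-[2-(benzyloxy)-1-hydroxyethylidene]-2,2-dimethyl-1,3-dioxane-4,6-dione
Product: 5 tert-butyl 4-(benzyloxy)-3-oxobutanoate, via benzyloxyacetylketene 4 (not isolated)
Conditions: t-BuOH (3 equiv), toluene, 90 °C
Reagents that add atoms: tert-butanol, CC(C)(C)O
Why: Thermal retro-[4+2] fragmentation of the acyl Meldrum's acid releases acetone and CO2 to give acylketene 4, which tert-butanol traps as the β-ketoester (acyl Meldrum's acid alcoholysis).

Step 3
Reactants: 5 tert-butyl 4-(benzyloxy)-3-oxobutanoate; 6 methyl (E)-but-2-enoate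
Product: 8 racemic trans tert-butyl 3-(benzyloxy)-2-hydroxy-6-methyl-4-oxocyclohex-2-ene-1-carboxylate (enol form of the 2,4-dione), via Michael adduct 7 (not isolated)
Conditions: KOtBu (1.1 equiv), t-BuOH/THF, rt → 80 °C; then 1 M HCl, 0 °C, to pH 3
Reagents that add atoms: none
Why: KOtBu deprotonates the doubly activated C2 of 5, and this enolate adds 1,4 to the β-carbon of 6 to give diester 7 (ring A bond C1–C6); proton transfer then produces the ketone enolate on the benzyloxy-bearing carbon, which attacks the methyl ester and expels methoxide (bond C3–C4), and immediate deprotonation of the resulting β-diketone pulls both equilibria forward. The closest known reaction is the Michael–Claisen (Michael–Dieckmann) annulation of acetoacetates with crotonates that gives dihydroorsellinates. The single ring closure is a 6-exo-trig acyl substitution by an enolate carbon (6-enolexo). The two sp3 centres C1 and C6 are set only by the thermodynamic preference for the trans isomer through the epimerizable C1, and both disappear on aromatization, so their configuration is irrelevant. The step needs regioselectivity only: the carbon between the two carbonyls is the most acidic and acts as Michael donor, the CH2OBn carbon is the one remaining enolizable position that can reach the methyl ester through a six-membered transition state, and the hindered tert-butyl ester resists attack and transesterification, so CH3 ends on C6 next to the carboxyl carbon and the benzyloxy oxygen on C3 between the two carbonyls.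

Step 4
Reactants: 8 racemic trans tert-butyl 3-(benzyloxy)-2-hydroxy-6-methyl-4-oxocyclohex-2-ene-1-carboxylate
Product: 11 tert-butyl 3-(benzyloxy)-2,4-dihydroxy-6-methylbenzoate, via C3-bromo dione 9 (not isolated), via C1-bromo keto ester 10 (not isolated)
Conditions: Br2 (1.0 equiv), NaOAc (2.2 equiv), DMF, 0 °C; then 60 °C
Reagents that add atoms: none
Why: Halogenation–dehydrohalogenation aromatization of a dihydroresorcylate: bromine first lands on the enol carbon C3 (9), which has no β-hydrogen and acts as a positive-bromine donor, so bromide-mediated transfer should move it to the acidic C1 (10), from where HBr is lost toward C6 and the dienone enolizes to the arene, the acetate buffer protecting the tert-butyl ester and benzyl ether.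

Step 5
Reactants: 11 tert-butyl 3-(benzyloxy)-2,4-dihydroxy-6-methylbenzoate
Product: 12 tert-butyl 3,4-bis(benzyloxy)-2-hydroxy-6-methylbenzoate
Conditions: BnBr (1.05 equiv), K2CO3 (1.2 equiv), acetone, 56 °C
Reagents that add atoms: benzyl bromide, BrCc1ccccc1
Why: Williamson etherification under weak base should occur only at the C4 hydroxyl, which is the more acidic (para to the ester) and is not held in the hydrogen bond that ties the C2 hydroxyl to the ester carbonyl, the usual selectivity of 2,4-dihydroxybenzoates.

Step 6
Reactants: 12 tert-butyl 3,4-bis(benzyloxy)-2-hydroxy-6-methylbenzoate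
Product: 13 tert-butyl 3,4-bis(benzyloxy)-2-methoxy-6-methylbenzoate
Conditions: MeI (3 equiv), K2CO3 (3 equiv), DMF, 50 °C
Reagents that add atoms: iodomethane, CI
Why: With the other two oxygens capped, the remaining chelated C2 phenol is methylated by excess iodomethane in DMF with gentle heating (Williamson etherification), conditions that leave the tert-butyl ester untouched.

Step 7
Reactants: 13 tert-butyl 3,4-bis(benzyloxy)-2-methoxy-6-methylbenzoate
Product: 14 3,4-bis(benzyloxy)-2-methoxy-6-methylbenzoic acid
Conditions: TFA/CH2Cl2 (1:4), 0 °C → rt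
Reagents that add atoms: none
Why: Acidolysis of the tert-butyl ester (alkyl–oxygen cleavage through the tert-butyl cation) is indifferent to the two ortho substituents that would block saponification, and aryl benzyl and methyl ethers survive cold dilute TFA.

Step 8
Reactants: 14 3,4-bis(benzyloxy)-2-methoxy-6-methylbenzoic acid; 15 orsellinaldehyde (2,4-dihydroxy-6-methylbenzaldehyde)
Product: 17 4-formyl-3-hydroxy-5-methylphenyl 3,4-bis(benzyloxy)-2-methoxy-6-methylbenzoate, via acyl chloride 16 (not isolated)
Conditions: (COCl)2, cat. DMF, CH2Cl2, 0 °C → rt, evaporate; then 15 (1.0 equiv), Et3N (1.1 equiv), cat. DMAP, CH2Cl2, 0 °C → rt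
Reagents that add atoms: none
Why: Conversion of the acid into acyl chloride 16 and base-mediated O-acylation of the phenol (acyl chloride esterification) should be selective for the C4 hydroxyl of 15, which is the more acidic and unchelated one, the C2 hydroxyl being locked in a hydrogen bond to the aldehyde.

Step 9
Reactants: 17 4-formyl-3-hydroxy-5-methylphenyl 3,4-bis(benzyloxy)-2-methoxy-6-methylbenzoate
Product: 18 4-{[3,4-bis(benzyloxy)-2-methoxy-6-methylbenzoyl]oxy}-2-hydroxy-6-methylbenzoic acid
Conditions: NaClO2, NaH2PO4, 2-methylbut-2-ene (excess), t-BuOH/THF/H2O, 0 °C → rt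
Reagents that add atoms: sodium chlorite, [Na+].[O-]Cl=O
Why: Pinnick oxidation converts the aryl aldehyde into the acid under buffered, mildly acidic conditions that do not touch the aryl ester or the benzyl ethers, the excess alkene removing the hypochlorous acid that would otherwise chlorinate the electron-rich rings.

Step 10
Reactants: 19 orsellinic acid (2,4-dihydroxy-6-methylbenzoic acid)
Product: 20 benzyl 2,4-dihydroxy-6-methylbenzoate (benzyl orsellinate)
Conditions: BnBr (1.05 equiv), KHCO3 (1.1 equiv), DMF, rt
Reagents that add atoms: benzyl bromide, BrCc1ccccc1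
Why: Hydrogencarbonate ionizes only the carboxyl group, so SN2 alkylation with benzyl bromide should give the benzyl ester and leave both phenols free.

Step 11
Reactants: 18 4-{[3,4-bis(benzyloxy)-2-methoxy-6-methylbenzoyl]oxy}-2-hydroxy-6-methylbenzoic acid; 20 benzyl 2,4-dihydroxy-6-methylbenzoate
Product: 22 benzyl 4-[(4-{[3,4-bis(benzyloxy)-2-methoxy-6-methylbenzoyl]oxy}-2-hydroxy-6-methylbenzoyl)oxy]-2-hydroxy-6-methylbenzoate, via mixed trifluoroacetic anhydride 21 (not isolated)
Conditions: (CF3CO)2O (2.5 equiv), toluene, 0 °C → rt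
Reagents that add atoms: none
Why: Trifluoroacetic anhydride turns the salicylic-type acid into mixed anhydride 21, and its electron-rich aroyl group is transferred to the unchelated C4 hydroxyl of 20 (mixed-anhydride esterification, the classical depside coupling), while the hydrogen-bonded ortho hydroxyls of both partners stay unreactive and the acidic medium leaves the existing aryl ester and the benzyl groups alone.

Step 12
Reactants: 22 benzyl 4-[(4-{[3,4-bis(benzyloxy)-2-methoxy-6-methylbenzoyl]oxy}-2-hydroxy-6-methylbenzoyl)oxy]-2-hydroxy-6-methylbenzoate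
Product: 23 4-[(4-{[3,4-dihydroxy-2-methoxy-6-methylbenzoyl]oxy}-2-hydroxy-6-methylbenzoyl)oxy]-2-hydroxy-6-methylbenzoic acid (target)
Conditions: H2 (1 atm), 10% Pd/C, EtOAc, rt
Reagents that add atoms: none
Why: Catalytic hydrogenolysis cleaves the two benzyl ethers and the benzyl ester in one neutral operation, which the two base-sensitive aryl ester (depside) links tolerate.

**Compound list**

1 | benzyloxyacetyl chloride | O=C(Cl)COCc1ccccc1 | starting material
2 | Meldrum's acid | CC1(C)OC(=O)CC(=O)O1 | starting material
3 | 5-[2-(benzyloxy)-1-hydroxyethylidene]-2,2-dimethyl-1,3-dioxane-4,6-dione | CC1(C)OC(=O)C(=C(O)COCc2ccccc2)C(=O)O1 | intermediate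
4 | benzyloxyacetylketene (formed in the flask) | O=C=CC(=O)COCc1ccccc1 | intermediate
5 | tert-butyl 4-(benzyloxy)-3-oxobutanoate | CC(C)(C)OC(=O)CC(=O)COCc1ccccc1 | intermediate
6 | methyl (E)-but-2-enoate | C/C=C/C(=O)OC | starting material
7 | 1-tert-butyl 5-methyl 2-[(benzyloxy)acetyl]-3-methylpentanedioate (diastereomer mixture, racemic, formed in the flask) | COC(=O)CC(C)C(C(=O)COCc1ccccc1)C(=O)OC(C)(C)C | intermediate
8 | racemic trans tert-butyl 3-(benzyloxy)-2-hydroxy-6-methyl-4-oxocyclohex-2-ene-1-carboxylate (one enantiomer drawn) | C[C@@H]1CC(=O)C(OCc2ccccc2)=C(O)[C@H]1C(=O)OC(C)(C)C | intermediate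
9 | tert-butyl 3-(benzyloxy)-3-bromo-6-methyl-2,4-dioxocyclohexane-1-carboxylate (stereoisomer mixture, formed in the flask) | CC1CC(=O)C(Br)(OCc2ccccc2)C(=O)C1C(=O)OC(C)(C)C | intermediate
10 | tert-butyl 3-(benzyloxy)-1-bromo-2-hydroxy-6-methyl-4-oxocyclohex-2-ene-1-carboxylate (stereoisomer mixture, formed in the flask) | CC1CC(=O)C(OCc2ccccc2)=C(O)C1(Br)C(=O)OC(C)(C)C | intermediate
11 | tert-butyl 3-(benzyloxy)-2,4-dihydroxy-6-methylbenzoate | Cc1cc(O)c(OCc2ccccc2)c(O)c1C(=O)OC(C)(C)C | intermediate
12 | tert-butyl 3,4-bis(benzyloxy)-2-hydroxy-6-methylbenzoate | Cc1cc(OCc2ccccc2)c(OCc2ccccc2)c(O)c1C(=O)OC(C)(C)C | intermediate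
13 | tert-butyl 3,4-bis(benzyloxy)-2-methoxy-6-methylbenzoate | COc1c(OCc2ccccc2)c(OCc2ccccc2)cc(C)c1C(=O)OC(C)(C)C | intermediate
14 | 3,4-bis(benzyloxy)-2-methoxy-6-methylbenzoic acid | COc1c(OCc2ccccc2)c(OCc2ccccc2)cc(C)c1C(=O)O | intermediate
15 | orsellinaldehyde (2,4-dihydroxy-6-methylbenzaldehyde) | Cc1cc(O)cc(O)c1C=O | starting material
16 | 3,4-bis(benzyloxy)-2-methoxy-6-methylbenzoyl chloride (formed in the flask) | COc1c(OCc2ccccc2)c(OCc2ccccc2)cc(C)c1C(=O)Cl | intermediate
17 | 4-formyl-3-hydroxy-5-methylphenyl 3,4-bis(benzyloxy)-2-methoxy-6-methylbenzoate | COc1c(OCc2ccccc2)c(OCc2ccccc2)cc(C)c1C(=O)Oc1cc(C)c(C=O)c(O)c1 | intermediate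
18 | 4-{[3,4-bis(benzyloxy)-2-methoxy-6-methylbenzoyl]oxy}-2-hydroxy-6-methylbenzoic acid | COc1c(OCc2ccccc2)c(OCc2ccccc2)cc(C)c1C(=O)Oc1cc(C)c(C(=O)O)c(O)c1 | intermediate
19 | orsellinic acid | Cc1cc(O)cc(O)c1C(=O)O | starting material
20 | benzyl 2,4-dihydroxy-6-methylbenzoate | Cc1cc(O)cc(O)c1C(=O)OCc1ccccc1 | intermediate
21 | mixed anhydride of 18 with trifluoroacetic acid (formed in the flask) | COc1c(OCc2ccccc2)c(OCc2ccccc2)cc(C)c1C(=O)Oc1cc(C)c(C(=O)OC(=O)C(F)(F)F)c(O)c1 | intermediate
22 | benzyl 4-[(4-{[3,4-bis(benzyloxy)-2-methoxy-6-methylbenzoyl]oxy}-2-hydroxy-6-methylbenzoyl)oxy]-2-hydroxy-6-methylbenzoate | COc1c(OCc2ccccc2)c(OCc2ccccc2)cc(C)c1C(=O)Oc1cc(C)c(C(=O)Oc2cc(C)c(C(=O)OCc3ccccc3)c(O)c2)c(O)c1 | intermediate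
23 | 4-[(4-{[3,4-dihydroxy-2-methoxy-6-methylbenzoyl]oxy}-2-hydroxy-6-methylbenzoyl)oxy]-2-hydroxy-6-methylbenzoic acid | COc1c(O)c(O)cc(C)c1C(=O)Oc1cc(C)c(C(=O)Oc2cc(C)c(C(=O)O)c(O)c2)c(O)c1 | target

**Step count**

Total: 12 steps. Longest linear sequence: 11 steps (steps 1–9, 11, 12); step 10 is a one-step side branch.

**Steps most likely to fail**

1. Step 3. The conjugate addition to a β-substituted acrylate is reversible and may stall, or the crotonate may be consumed by base-induced self-condensation before the Dieckmann closure can pull the sequence forward. The fallback sets out from 1 and moves the ketone into the acceptor. Amidation of 1 with N,O-dimethylhydroxylamine hydrochloride and Et3N should give 2-(benzyloxy)-N-methoxy-N-methylacetamide F1. Weinreb ketone synthesis with 1-propenylmagnesium bromide should give (E)-1-(benzyloxy)pent-3-en-2-one F2 (the Z isomer would serve equally). Michael addition of tert-butyl methyl malonate under KOtBu in t-BuOH should give 1-tert-butyl 3-methyl 2-[5-(benzyloxy)-4-oxopentan-2-yl]propanedioate F3, not isolated. Its CH2OBn enolate closes onto the methyl ester (Claisen condensation), and the route is rejoined at 8.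

2. Step 4. Transfer of bromine away from the blocked C3 position may be slow, so that the newly formed electron-rich arene is brominated at C5 while unreacted dione remains, or the C3 bromo ether may fragment with loss of the benzyl group. The fallback sets out from 8 and uses no halogen: dehydrogenation with DDQ in dioxane at 80 °C, by hydride abstraction from C6 of the enol followed by tautomerization, should lead directly to 11.

3. Step 11. Under the acidic anhydride conditions the unprotected ring B ortho hydroxyl may be acylated (self-condensation), or the existing ring A–ring B ester may scramble. The fallback sets out from 17. Benzylation (BnBr, K2CO3, DMF, rt) should give 3-(benzyloxy)-4-formyl-5-methylphenyl 3,4-bis(benzyloxy)-2-methoxy-6-methylbenzoate F4. Pinnick oxidation should give 2-(benzyloxy)-4-{[3,4-bis(benzyloxy)-2-methoxy-6-methylbenzoyl]oxy}-6-methylbenzoic acid F5. Steglich esterification with 20 (DCC, cat. DMAP, CH2Cl2) should give benzyl 4-[(2-(benzyloxy)-4-{[3,4-bis(benzyloxy)-2-methoxy-6-methylbenzoyl]oxy}-6-methylbenzoyl)oxy]-2-hydroxy-6-methylbenzoate F6. Hydrogenolysis (H2, 10% Pd/C, EtOAc) rejoins the route at 23.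

**Further compounds**

F1 | step 3 | 2-(benzyloxy)-N-methoxy-N-methylacetamide | CON(C)C(=O)COCc1ccccc1
F2 | step 3 | (E)-1-(benzyloxy)pent-3-en-2-one | C/C=C/C(=O)COCc1ccccc1
F3 | step 3 | 1-tert-butyl 3-methyl 2-[5-(benzyloxy)-4-oxopentan-2-yl]propanedioate | COC(=O)C(C(C)CC(=O)COCc1ccccc1)C(=O)OC(C)(C)C
F0 | step 4 | none | none
F4 | step 11 | 3-(benzyloxy)-4-formyl-5-methylphenyl 3,4-bis(benzyloxy)-2-methoxy-6-methylbenzoate | COc1c(OCc2ccccc2)c(OCc2ccccc2)cc(C)c1C(=O)Oc1cc(C)c(C=O)c(OCc2ccccc2)c1
F5 | step 11 | 2-(benzyloxy)-4-{[3,4-bis(benzyloxy)-2-methoxy-6-methylbenzoyl]oxy}-6-methylbenzoic acid | COc1c(OCc2ccccc2)c(OCc2ccccc2)cc(C)c1C(=O)Oc1cc(C)c(C(=O)O)c(OCc2ccccc2)c1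
F6 | step 11 | benzyl 4-[(2-(benzyloxy)-4-{[3,4-bis(benzyloxy)-2-methoxy-6-methylbenzoyl]oxy}-6-methylbenzoyl)oxy]-2-hydroxy-6-methylbenzoate | COc1c(OCc2ccccc2)c(OCc2ccccc2)cc(C)c1C(=O)Oc1cc(C)c(C(=O)Oc2cc(C)c(C(=O)OCc3ccccc3)c(O)c2)c(OCc2ccccc2)c1
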